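The target is the 3,5-syn diacetate (3R,5S) of a 1-aryldodecane-3,5-diol. Everything rests on breaking C5–O and C6–C7 together: a diphenylsilyl hydride placed on O3 of an (R)-homoallylic alcohol is added across the terminal C5=C6 alkene under rhodium and carbon monoxide. In one operation silicon bonds to C5 (a masked hydroxyl, held cis to the C3 side chain in a new five-membered 1,2-oxasilolane O3–Si–C5–C4–C3) and CO is incorporated as the aldehyde carbon C7. The feature used is the 1,3 relation of O3 and O5 with C6/C7 just beyond. The precursor is the O-benzyl (R)-1-arylhex-5-en-3-yl diphenylsilyl ether; Wittig extension, Tamao oxidation, acetylation and one hydrogenation complete the route.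

Key step: step 5

Remark: the C7=C8 geometry of 14–16 is drawn Z, the isomer expected to predominate; any E isomer converges on the same product in step 9.

Step 1
Reactants: 1 4-(3-hydroxypropyl)-2-methoxyphenol (dihydroconiferyl alcohol)
Product: 2 3-[4-(benzyloxy)-3-methoxyphenyl]propan-1-ol
Conditions: BnBr (1.1 equiv), K2CO3, acetone, reflux
Reagents that add atoms: benzyl bromide, BrCc1ccccc1
Why: Williamson ether synthesis; carbonate deprotonates only the phenol, so the primary alcohol should stay free, and no stereocentre is involved.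

Step 2
Reactants: 2 3-[4-(benzyloxy)-3-methoxyphenyl]propan-1-ol
Product: 3 3-[4-(benzyloxy)-3-methoxyphenyl]propanal
Conditions: TEMPO (10 mol %), PhI(OAc)2 (1.1 equiv), CH2Cl2, rt
Reagents that add atoms: none
Why: TEMPO/oxoammonium oxidation of a primary alcohol under non-aqueous conditions should stop at the aldehyde and leave the benzyl aryl ether untouched.

Step 3
Reactants: 3 3-[4-(benzyloxy)-3-methoxyphenyl]propanal; 4 allylmagnesium bromide
Product: 7 (3R)-1-[4-(benzyloxy)-3-methoxyphenyl]hex-5-en-3-ol, via B-allyldiisopinocampheylborane 5 (not isolated), via diisopinocampheylborinate of the product 6 (not isolated)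
Conditions: (−)-Ipc2BOMe, 4, Et2O, 0 °C → rt; then 3, −78 °C; then 3 M NaOH, 30% H2O2, rt
Reagents that add atoms: none
Why: Brown asymmetric allylboration: the allylborane made from (−)-B-methoxydiisopinocampheylborane [(+)-α-pinene series] should deliver allyl through a closed chair transition state to the Si face of the aldehyde, which sets C3 as R under reagent control; alkaline peroxide then cleaves the borinate.

Step 4
Reactants: 7 (3R)-1-[4-(benzyloxy)-3-methoxyphenyl]hex-5-en-3-ol; 8 chlorodiphenylsilane
Product: 9 {[(3R)-1-[4-(benzyloxy)-3-methoxyphenyl]hex-5-en-3-yl]oxy}diphenylsilane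
Conditions: Et3N, DMAP (cat.), CH2Cl2, 0 °C → rt; filtered under Ar, used crude
Reagents that add atoms: none
Why: Silyl ether formation by substitution at silicon with an amine base; the Si–H bond is kept for the next step and C3 is not touched.

Step 5
Reactants: 9 {[(3R)-1-[4-(benzyloxy)-3-methoxyphenyl]hex-5-en-3-yl]oxy}diphenylsilane; 10 carbon monoxide
Product: 11 2-[(3R,5R)-5-{2-[4-(benzyloxy)-3-methoxyphenyl]ethyl}-2,2-diphenyl-1,2-oxasilolan-3-yl]acetaldehyde
Conditions: Rh(acac)(CO)2 (2 mol %), CO (ca. 60 bar), benzene, 60 °C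
Reagents that add atoms: none
Why: Rhodium-catalysed intramolecular alkene silylformylation, a known reaction of homoallylic hydrosilyl ethers: Rh(I) adds oxidatively to Si–H, the tethered C5=C6 alkene inserts into Rh–Si, CO inserts into the resulting C6–Rh bond and C–H reductive elimination frees the aldehyde, whose carbon is C7. The 1,2-oxasilolane (O3–Si–C5–C4–C3) closes by a 5-exo silylmetalation, because the three-atom O–Si tether disfavours delivery of silicon to the terminal C6 (6-endo). The new stereocentre C5 is set by the C3 stereocentre: in the envelope-shaped insertion transition state the arylethyl group on C3 and the C5–C6 bond should both sit pseudo-equatorial, which leads to the cis-3,5 ring and hence the 1,3-syn relationship. The step needs formylation to outrun plain hydrosilylation and alkene migration, which the terminal unhindered alkene and high CO pressure should secure by trapping the primary alkyl–rhodium before C–H elimination or β-hydride loss. Benzyl ether, aryl ring and Si–Ph bonds are spectators under these neutral conditions.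

Step 6
Reactants: 11 2-[(3R,5R)-5-{2-[4-(benzyloxy)-3-methoxyphenyl]ethyl}-2,2-diphenyl-1,2-oxasilolan-3-yl]acetaldehyde; 12 pentyltriphenylphosphonium bromide
Product: 14 (3S,5R)-5-{2-[4-(benzyloxy)-3-methoxyphenyl]ethyl}-3-[(2Z)-hept-2-en-1-yl]-2,2-diphenyl-1,2-oxasilolane, via pentylidenetriphenylphosphorane 13 (not isolated)
Conditions: 12 (1.15 equiv), NaHMDS (1.1 equiv), THF, 0 °C; then 11, −78 °C → 0 °C
Reagents that add atoms: none
Why: Wittig olefination with a salt-free non-stabilised ylide, which should react with the aldehyde at −78 °C much faster than with the silyl ether and give mainly the Z alkene; C5 is β to the carbonyl and cannot epimerise (its descriptor changes from R to S only through CIP priorities).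

Step 7
Reactants: 14 (3S,5R)-5-{2-[4-(benzyloxy)-3-methoxyphenyl]ethyl}-3-[(2Z)-hept-2-en-1-yl]-2,2-diphenyl-1,2-oxasilolane
Product: 15 (3R,5S,7Z)-1-[4-(benzyloxy)-3-methoxyphenyl]dodec-7-ene-3,5-diol
Conditions: 30% H2O2 (excess), KF, KHCO3, THF/MeOH (1:1), 50 °C
Reagents that add atoms: hydrogen peroxide, OO
Why: Tamao oxidation: the fluoride-activated alkoxysilane takes up hydroperoxide and C5 migrates from silicon to oxygen with retention, so the cis ring should become the 3,5-syn diol; the isolated alkene and the benzyl ether are inert to buffered peroxide.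

Step 8
Reactants: 15 (3R,5S,7Z)-1-[4-(benzyloxy)-3-methoxyphenyl]dodec-7-ene-3,5-diol
Product: 16 (3R,5S,7Z)-1-[4-(benzyloxy)-3-methoxyphenyl]dodec-7-ene-3,5-diyl diacetate
Conditions: Ac2O, pyridine, DMAP (cat.), CH2Cl2, rt
Reagents that add atoms: acetic anhydride, CC(=O)OC(C)=O
Why: DMAP-catalysed acylation of the two secondary alcohols; the phenol is still benzylated, so no selective removal of an aryl acetate is needed later.

Step 9
Reactants: 16 (3R,5S,7Z)-1-[4-(benzyloxy)-3-methoxyphenyl]dodec-7-ene-3,5-diyl diacetate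
Product: 17 (3R,5S)-1-(4-hydroxy-3-methoxyphenyl)dodecane-3,5-diyl diacetate
Conditions: H2 (1 atm), 10% Pd/C, EtOAc, rt
Reagents that add atoms: none
Why: Heterogeneous catalytic hydrogenation should saturate C7=C8 and hydrogenolyse the benzyl aryl ether in one operation; the acetates are neither allylic nor benzylic and both stereocentres stay as set.

Compound list
1 | 4-(3-hydroxypropyl)-2-methoxyphenol (dihydroconiferyl alcohol) | COc1cc(CCCO)ccc1O | starting material
2 | 3-[4-(benzyloxy)-3-methoxyphenyl]propan-1-ol | COc1cc(CCCO)ccc1OCc1ccccc1 | intermediate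
3 | 3-[4-(benzyloxy)-3-methoxyphenyl]propanal | COc1cc(CCC=O)ccc1OCc1ccccc1 | intermediate
4 | allylmagnesium bromide (solution in Et2O) | C=CC[Mg]Br | starting material
5 | B-allyldiisopinocampheylborane, isopinocampheyl groups from (+)-α-pinene | C=CCB([C@@H]1C[C@@H]2C[C@H]([C@H]1C)C2(C)C)[C@@H]1C[C@@H]2C[C@H]([C@H]1C)C2(C)C | intermediate (not isolated)
6 | (3R)-1-[4-(benzyloxy)-3-methoxyphenyl]hex-5-en-3-yl diisopinocampheylborinate | C=CC[C@@H](CCc1ccc(OCc2ccccc2)c(OC)c1)OB([C@@H]1C[C@@H]2C[C@H]([C@H]1C)C2(C)C)[C@@H]1C[C@@H]2C[C@H]([C@H]1C)C2(C)C | intermediate (not isolated)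
7 | (3R)-1-[4-(benzyloxy)-3-methoxyphenyl]hex-5-en-3-ol | C=CC[C@@H](CCc1ccc(OCc2ccccc2)c(OC)c1)O | intermediate
8 | chlorodiphenylsilane | Cl[SiH](c1ccccc1)c1ccccc1 | starting material
9 | {[(3R)-1-[4-(benzyloxy)-3-methoxyphenyl]hex-5-en-3-yl]oxy}diphenylsilane | C=CC[C@@H](CCc1ccc(OCc2ccccc2)c(OC)c1)O[SiH](c1ccccc1)c1ccccc1 | intermediate
10 | carbon monoxide | [C-]#[O+] | starting material
11 | 2-[(3R,5R)-5-{2-[4-(benzyloxy)-3-methoxyphenyl]ethyl}-2,2-diphenyl-1,2-oxasilolan-3-yl]acetaldehyde (cis) | O=CC[C@H]1C[C@@H](CCc2ccc(OCc3ccccc3)c(OC)c2)O[Si]1(c1ccccc1)c1ccccc1 | intermediate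
12 | pentyltriphenylphosphonium bromide | CCCCC[P+](c1ccccc1)(c1ccccc1)c1ccccc1.[Br-] | starting material
13 | pentylidenetriphenylphosphorane | CCCCC=P(c1ccccc1)(c1ccccc1)c1ccccc1 | intermediate (not isolated)
14 | (3S,5R)-5-{2-[4-(benzyloxy)-3-methoxyphenyl]ethyl}-3-[(2Z)-hept-2-en-1-yl]-2,2-diphenyl-1,2-oxasilolane (cis) | CCCC/C=C\C[C@H]1C[C@@H](CCc2ccc(OCc3ccccc3)c(OC)c2)O[Si]1(c1ccccc1)c1ccccc1 | intermediate
15 | (3R,5S,7Z)-1-[4-(benzyloxy)-3-methoxyphenyl]dodec-7-ene-3,5-diol | CCCC/C=C\C[C@@H](C[C@@H](CCc1ccc(OCc2ccccc2)c(OC)c1)O)O | intermediate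
16 | (3R,5S,7Z)-1-[4-(benzyloxy)-3-methoxyphenyl]dodec-7-ene-3,5-diyl diacetate | CCCC/C=C\C[C@@H](C[C@@H](CCc1ccc(OCc2ccccc2)c(OC)c1)OC(C)=O)OC(C)=O | intermediate
17 | (3R,5S)-1-(4-hydroxy-3-methoxyphenyl)dodecane-3,5-diyl diacetate | CCCCCCC[C@@H](C[C@@H](CCc1ccc(O)c(OC)c1)OC(C)=O)OC(C)=O | target

Total step count: 9. Longest linear sequence: 9 steps (1 → 17).

Steps most likely to fail

Step 5. The process at risk is capture of the primary alkyl–rhodium by CO (plain hydrosilylation or alkene migration may win) and the cis/trans discrimination in the ring-forming insertion. The fallback leaves the route at 7 and re-enters at 17, building the syn-1,3-diol by iodocarbonate chemistry instead. Alcohol 7 is converted with Boc2O/DMAP in MeCN into tert-butyl (3R)-1-[4-(benzyloxy)-3-methoxyphenyl]hex-5-en-3-yl carbonate F1. Iodine monobromide in toluene at −85 °C should induce iodocarbonate cyclisation to the cis-4,6-disubstituted 1,3-dioxan-2-one F2, with 1,3-syn induction through a chair carrying both substituents equatorial. K2CO3 in MeOH should give the syn epoxy alcohol F3. n-Hexylmagnesium bromide with catalytic CuI in THF at −40 °C should open the epoxide at its terminal carbon to the saturated syn diol F4. Acetylation (Ac2O, pyridine, DMAP) gives the benzyl-protected saturated diacetate F5, and hydrogenolysis (H2, Pd/C, EtOAc) gives 17.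

Step 6. The process at risk is attack of the basic ylide on the strained Si–O bond, or base-induced self-condensation of the β-silyl aldehyde, in competition with olefination. The fallback leaves at 11 and re-enters at 15 by reversing oxidation and olefination. Tamao oxidation of 11 (KF, KHCO3, H2O2, THF/MeOH, rt) should release the 3,5-dihydroxy aldehyde, which closes onto O3 as the six-membered lactol (4R,6R)-6-{2-[4-(benzyloxy)-3-methoxyphenyl]ethyl}oxane-2,4-diol F6. A lactol Wittig reaction with an excess (about 3.5 equiv) of ylide 13 in THF, −78 °C → rt, should then give diol 15 directly, with no silicon present during the basic step.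

Step 3. The process at risk is incomplete facial discrimination in the allyl transfer to an unbranched aldehyde, which would leave enantiomerically impure 7 that no later step can upgrade. The fallback leaves at 3 and returns at 7 by a catalytic Keck allylation: allyltributylstannane, (S)-BINOL/Ti(OiPr)4 (10 mol %), 4 Å molecular sieves, CH2Cl2, −20 °C. Stereocontrol then comes from a chiral Lewis acid bound to the aldehyde with an achiral allyl donor; the (S)-ligand is expected to direct allyl to the same Si face. No new compound arises (F0).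

Further compounds
F1 | step 5 | tert-butyl (3R)-1-[4-(benzyloxy)-3-methoxyphenyl]hex-5-en-3-yl carbonate | C=CC[C@@H](CCc1ccc(OCc2ccccc2)c(OC)c1)OC(=O)OC(C)(C)C
F2 | step 5 | (4R,6R)-4-{2-[4-(benzyloxy)-3-methoxyphenyl]ethyl}-6-(iodomethyl)-1,3-dioxan-2-one (cis) | IC[C@H]1C[C@@H](CCc2ccc(OCc3ccccc3)c(OC)c2)OC(=O)O1
F3 | step 5 | (2R)-4-[4-(benzyloxy)-3-methoxyphenyl]-1-[(2R)-oxiran-2-yl]butan-2-ol | C1O[C@@H]1C[C@@H](CCc1ccc(OCc2ccccc2)c(OC)c1)O
F4 | step 5 | (3R,5S)-1-[4-(benzyloxy)-3-methoxyphenyl]dodecane-3,5-diol | CCCCCCC[C@@H](C[C@@H](CCc1ccc(OCc2ccccc2)c(OC)c1)O)O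
F5 | step 5 | (3R,5S)-1-[4-(benzyloxy)-3-methoxyphenyl]dodecane-3,5-diyl diacetate | CCCCCCC[C@@H](C[C@@H](CCc1ccc(OCc2ccccc2)c(OC)c1)OC(C)=O)OC(C)=O
F6 | step 6 | (4R,6R)-6-{2-[4-(benzyloxy)-3-methoxyphenyl]ethyl}oxane-2,4-diol (anomer mixture) | OC1C[C@H](O)C[C@@H](CCc2ccc(OCc3ccccc3)c(OC)c2)O1
F0 | step 3 | none | none
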